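## The problem

The target is the C9 caffeate of (−)-lariciresinol: an oxolane (O1, C2–C5) with a guaiacyl ring on C2, an acyloxymethyl group (C9) on C3 and a guaiacylmethyl group (C7') on C4. Nothing is fused to the ring, so the three contiguous stereocentres (2R,3S,4S) have to be set on a single, flexible five-membered ring. The 2,3-trans relation is the relaxed one and can be left to equilibration if C3 is made epimerisable. The 3,4-cis relation is contra-thermodynamic and needs a kinetic event steered by C3. C2 has no neighbour to lean on and must come from a chiral reagent or catalyst, after which it can govern C3. The C2–O1 bond is a benzylic ether para to an oxygen substituent, so acid can ionise it, with epimerisation, solvolysis or Friedel–Crafts closure onto the other guaiacyl ring as consequences. The catechol cinnamate tolerates neither hydride, enolate bases, hydrogenation, hydroxide nor oxidants, so it must be attached last and unmasked by fluoride. Four phenols and one primary alcohol have to be told apart, since only the C9 hydroxyl is acylated. The enabling feature is that O1–C2(aryl)–C3(C9)–C4–C5, read with C5 as a carbonyl and C9 as a carboxyl, is a γ-aryl paraconic lactone. C2 is then an aldehyde carbon and C3 the β-carbon of a 4-oxobutenoate, two electrophilic carbons that a carbene can join by inverting the polarity of one; in that oxidation state C3–H is acidic and C4 is activated by the lactone carbonyl.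

## Retrosynthesis

**Ester bond C9–O.** The target 24 is traced to its tetrasilyl ether 23, and this to alcohol 19 and the bis-silyl acid 22 (from caffeic acid 20 through the silyl ester 21). The cinnamate is the most fragile group and survives none of the ring-building chemistry, so this cut has no rival. The forward steps are a carbodiimide esterification and a buffered fluoride deprotection, both compatible with the ester and the benzylic ether.

**C9 oxygen.** Alcohol 19 comes from the tris-silyl ether 18 by removal of the one alkyl silyl group. The same silyl group on alkyl and aryl oxygen is differentiated by mechanism: acid removes the alkyl ether first, fluoride removes the aryl ethers at the end. This saves a second protecting group type.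

**C5 oxidation level.** Oxolane 18 is traced through the primary tosylate 17 and diol 16 to the 3,4-cis lactone 15. The C5 carbonyl is needed up to this point to activate C4. Reduction to the diol and reclosure at the same O1–C5 connection avoids Lewis acids next to the benzylic ether; the direct lactol reduction is held in reserve. The forward reactions must leave C2 untouched, and displacement at the primary carbon C5 does so.

**C4–C7' bond and the C4 stereocentre.** Lactone 15 comes from benzylidene lactone 14 by hydrogenation, and 14 from lactone 9 and aldehyde 10 by aldol addition (via enolate 11 to adduct 12) and elimination (via mesylate 13). Direct benzylation of the enolate would place the benzyl group trans to C9, the wrong relation, and would need a benzyl bromide made in two more steps. Condensation followed by hydrogen delivery anti to the C3 substituent gives the cis relation directly. Aldehyde 10 is one step from vanillin 1.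

**C9 oxidation level.** Lactone 9 is traced through diol-phenol 8 and acid 7 to the trans ester 5, with the ring-opened salt 6 as the transient form during saponification. C9 must be reduced before C4 is enolised, because an ester at C9 would make C3–H compete with C4–H and its enolate could expel the lactone carboxylate. The hydroxide that cleaves the ethyl ester also removes the aryl pivalate, and one silylation then protects phenol and alcohol together.

**C3 configuration.** The trans ester 5 comes from the cis ester 4 by base equilibration at C3. Only a single diastereomer is equilibrated, so that one C2 configuration enters; equilibrating a kinetic mixture could erode enantiomeric purity if the two diastereomers differ at C2.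

**C2–C3 and O1–C5 (key disconnection).** Cis ester 4 is cut to aldehyde 2 and enal 3. The neighbouring cut, an auxiliary-controlled aldol of a succinate enolate, needs a stoichiometric auxiliary and more steps and is kept as the reserve. The carbene route makes both bonds, the ring and C2 in one catalytic step from two simple pieces. It asks for cross-annulation in preference to self-annulation of the very electrophilic enal. A silyloxy group would leave the aldehyde electron-rich and a poor partner, so the phenol of vanillin 1 is masked as the electron-withdrawing pivalate 2.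

## Roads not taken

**Alternative 1:** The cut is C4–C7'. A γ-aryl lactone carrying the second aryl unit as a benzyl ether on the C9 oxygen and a diazo group at C4 (A1) would be treated with Rh2(OAc)4. The carbenoid at C4 inserts into a benzylic C–H bond of the ether and gives the cis-fused bicyclic lactone ether A2; reductive cleavage of the temporary C7'–O bond would later free the benzyl group and the C9 alcohol.
- Merits: the 3,4-cis relation follows from the cis fusion of two five-membered rings, a structural guarantee; the C–H bond is doubly activated (benzylic, next to oxygen).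
- Weak points: A1 still has to be built from a lactone like 8, so C2 and C3 are not addressed. Diazo transfer to a simple lactone needs prior activation. The carbenoid can also attack the ether oxygen or the electron-rich ring. The C7'–O bond must later be cleaved beside the C2–O1 benzylic bond, which forces an electron-poor sulfonate on the C2 aryl ring and a protecting-group exchange before the caffeate can be attached.
- Comparison: this road is better for the C4 stereocentre. The chosen plan sets against it a shorter sequence, uniform silyl protection, and hydrogen delivery anti to the C3 substituent with an independent reserve.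

**Alternative 2:** The cut is C3–C4. An enantioenriched benzylic ether A3, with a terminal epoxide across C3/C9 and a cinnamyl group on O1, would be treated with Cp2TiCl (trivalent titanium, from Cp2TiCl2 and Zn). Homolytic epoxide opening gives a C3 radical that closes 5-exo-trig onto the cinnamyl alkene; the benzylic radical is reduced and protonated to give A4, the bis-silyl lariciresinol with free C9 hydroxyl.
- Merits: A4 is the functional equivalent of alcohol 19 and would be reached in well under half the steps; the C9 hydroxyl emerges already differentiated.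
- Weak points: C2 is the only stereocentre in A3 and must control both C3 and C4 in one radical closure. The 3,4 relation depends on a small preference between transition-state conformers and cannot be corrected afterwards. A3 itself needs an asymmetric step of its own, and titanium is used stoichiometrically.
- Comparison: in step count this road is clearly better. The chosen plan sets against it that each stereocentre is placed by a separate, correctable event: a catalyst for C2, equilibrium for C3, face-selective hydrogenation for C4.

**Alternative 3:** The cuts are C2–C3 and C4–C5. CsF would generate a carbonyl ylide from the chloro silylmethyl ether A6, and the ylide would add across C3=C4 of butenolide A5 anti to its C7' aryl group, giving the cis-fused furofuranone A7. Hydrogenolysis of the lactone C7'–O bond would then unveil the benzyl group and a C9 carboxyl.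
- Merits: the oxolane and two C–C bonds form in one step; 3,4-cis is guaranteed by suprafacial addition to a ring alkene; the directing centre C7' is erased afterwards; the route is highly convergent.
- Weak points: a non-stabilised ylide offers no secure regiochemistry (the aryl-bearing terminus must bond to C3) and no secure endo/exo preference (C2). The ylide precursor is a moisture-sensitive α-chloro ether. The hydrogenolysis must distinguish two benzylic C–O bonds on identical aryl rings.
- Comparison: this road is at least as good for 3,4-cis and for convergence. The chosen plan sets against it an unambiguous C2–C3 bond (homoenolate carbon to aldehyde carbon), thermodynamic correction at C3, and no stereocentre that has to be destroyed.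

Key step: step 2

## Remarks before the steps

- Locants O1, C2, C3, C4, C5, C7' and C9 refer throughout to the oxolane of the target and its exocyclic carbons; systematic names of the lactones use their own locants. TBS = tert-butyldimethylsilyl, TBSO = tert-butyldimethylsilyloxy, Piv = 2,2-dimethylpropanoyl.
- In step 2 whichever antipode of the triazolium salt delivers the (2R) lactone is taken; the two are equally available.

## Route

Step 1
Reactants: 1 vanillin
Product: 2 4-formyl-2-methoxyphenyl 2,2-dimethylpropanoate (4-O-pivaloylvanillin)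
Conditions: PivCl, Et3N, DMAP (cat.), CH2Cl2, 0 °C to rt
Reagents that add atoms: pivaloyl chloride, CC(C)(C)C(=O)Cl
Why: Phenol acylation; the hindered pivalate turns the electron-donating phenol oxygen into an electron-withdrawing group, which raises the electrophilicity of the formyl group for step 2, and it is later removed by the hydroxide of step 4 at no extra cost.

Step 2
Reactants: 2 4-O-pivaloylvanillin; 3 ethyl (E)-4-oxobut-2-enoate
Product: 4 ethyl (2R,3S)-2-[3-methoxy-4-(pivaloyloxy)phenyl]-5-oxooxolane-3-carboxylate (2,3-cis lactone)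
Conditions: cis-2-mesityl-5a,10b-dihydro-4H,6H-indeno[2,1-b][1,2,4]triazolo[4,3-d][1,4]oxazin-2-ium chloride (10 mol %, the enantiomer that gives 2R), DBU (10 mol %), 2 (2 equiv), 3 added over 6 h, THF, rt; chromatographic removal of the minor 2,3-trans lactone
Reagents that add atoms: none
Why: The triazolylidene freed by DBU adds to the formyl group of 3 and proton transfer gives the Breslow intermediate, whose β-carbon (C3, carrying the ester that becomes C9) is now nucleophilic. It adds to the formyl carbon of 2 (C2), making C2–C3; tautomerisation to the acyl azolium lets the C2 alkoxide (O1) acylate C5 in a 5-exo-trig lactonisation that closes the ring and returns the carbene. The closest known reaction type is the carbene-catalysed homoenolate annulation of enals with aryl aldehydes to γ-butyrolactones. C2 is set by the chiral aminoindanol-derived triazolium, which differentiates the faces of the aldehyde in the C–C bond-forming step; C3 arises kinetically (cis expected, as with β-aryl enals) and is not relied on, since step 3 resets it. The step needs cross-annulation in preference to self-annulation of the very electrophilic enal, and C–C bond formation in preference to protonation of the homoenolate at C3: the pivaloyloxy group brings 2 into the range of the halo- and ester-substituted benzaldehydes that serve best in this reaction class, 2 is kept in excess while 3 is added slowly, and a strong amidine base with a weakly acidic conjugate acid favours the homoenolate pathway. Isolating the single diastereomer 4 ensures that only one C2 configuration enters the equilibration of step 3.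

Step 3
Reactants: 4 2,3-cis lactone ester
Product: 5 ethyl (2R,3R)-2-[3-methoxy-4-(pivaloyloxy)phenyl]-5-oxooxolane-3-carboxylate (2,3-trans lactone)
Conditions: DBU (0.5 equiv), THF, rt
Reagents that add atoms: none
Why: Epimerisation through the ester enolate at C3 settles the ester trans to the aryl group, the more stable arrangement, while C2 carries no acidic hydrogen and is untouched. Loss of the lactone carboxylate from this enolate is the reverse of a 5-endo-trig closure and should be slow with an amidine base at room temperature.

Step 4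
Reactants: 5 2,3-trans lactone ester
Product: 7 (2R,3R)-2-(4-hydroxy-3-methoxyphenyl)-5-oxooxolane-3-carboxylic acid, via trilithium hydroxy diacid salt 6 (not isolated)
Conditions: LiOH·H2O (6 equiv), THF/H2O, 0 °C to rt; then 1 M HCl to pH 2, rt
Reagents that add atoms: lithium hydroxide, [Li+].[OH-]
Why: Saponification cleaves the ethyl ester, the aryl pivalate and the lactone to salt 6, whose C3–H, flanked by a carboxylate, is not acidic. On acidification the γ-hydroxy acid recloses through the C5 carboxyl to the five-membered lactone, not through C9 to a four-membered one.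

Step 5
Reactants: 7 trans paraconic acid
Product: 8 (4S,5R)-5-(4-hydroxy-3-methoxyphenyl)-4-(hydroxymethyl)oxolan-2-one
Conditions: BH3·SMe2 (3 equiv), THF, 0 °C to rt; MeOH quench
Reagents that add atoms: none
Why: Chemoselective borane reduction of a carboxylic acid beside a lactone, standard for paraconic acids: the acid itself activates the electrophilic borane, which leaves the lactone carbonyl alone. A neutral work-up avoids translactonisation onto the new hydroxyl.

Step 6
Reactants: 8 hydroxymethyl lactone
Product: 9 (4S,5R)-5-[3-methoxy-4-(TBSO)phenyl]-4-[(TBSO)methyl]oxolan-2-one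
Conditions: TBSCl (2.5 equiv), imidazole, DMF, 0 °C to rt
Reagents that add atoms: tert-butyldimethylsilyl chloride, CC(C)(C)[Si](C)(C)Cl
Why: Imidazole-promoted silylation of phenol and primary alcohol in one operation; the weak base does not open or isomerise the lactone.

Step 7
Reactants: 1 vanillin
Product: 10 3-methoxy-4-(TBSO)benzaldehyde
Conditions: TBSCl, imidazole, DMF, rt
Reagents that add atoms: tert-butyldimethylsilyl chloride, CC(C)(C)[Si](C)(C)Cl
Why: Standard phenol silylation; the silyl ether survives enolate, hydrogenation and hydride conditions and leaves with fluoride at the end.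

Step 8
Reactants: 9 bis-silyl lactone; 10 3-methoxy-4-(TBSO)benzaldehyde
Product: 12 (3S,4S,5R)-3-{hydroxy[3-methoxy-4-(TBSO)phenyl]methyl}-5-[3-methoxy-4-(TBSO)phenyl]-4-[(TBSO)methyl]oxolan-2-one (both carbinol epimers), via lithium lactone enolate 11 (not isolated)
Conditions: LiN(SiMe3)2 (1.1 equiv), THF, −78 °C; then 10, −78 °C; aq. NH4Cl
Reagents that add atoms: none
Why: Aldol addition of a lactone lithium enolate to an aryl aldehyde forms C4–C7'. The aldehyde approaches C4 anti to the C3 substituent, but this centre and the carbinol centre are both erased in step 9, so their ratio is of no consequence.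

Step 9
Reactants: 12 aldol adduct
Product: 14 (3E,4S,5R)-3-{[3-methoxy-4-(TBSO)phenyl]methylidene}-5-[3-methoxy-4-(TBSO)phenyl]-4-[(TBSO)methyl]oxolan-2-one, via benzylic mesylate 13 (not isolated)
Conditions: MsCl, Et3N, CH2Cl2, 0 °C; then DBU, rt
Reagents that add atoms: none
Why: Mesylation and base-induced β-elimination (E1cB) give the conjugated (E)-benzylidene lactone from either carbinol epimer. C3 is not conjugated to the carbonyl in a way that makes its hydrogen acidic, so it is untouched.

Step 10
Reactants: 14 (E)-benzylidene lactone
Product: 15 (3S,4S,5R)-3-{[3-methoxy-4-(TBSO)phenyl]methyl}-5-[3-methoxy-4-(TBSO)phenyl]-4-[(TBSO)methyl]oxolan-2-one (3,4-cis lactone)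
Conditions: H2 (1 atm), 10% Pd/C, EtOAc, rt, stopped after one equivalent
Reagents that add atoms: none
Why: Heterogeneous syn hydrogenation of an α-benzylidene lactone. Allylic 1,3-strain with the arylidene group holds the C3 silyloxymethyl group pseudoaxial, so hydrogen reaches C4 from the opposite face and the new benzyl group ends cis to C9, the contra-thermodynamic relation. Neutral conditions and limited hydrogen uptake spare the benzylic lactone C–O bond.

Step 11
Reactants: 15 3,4-cis lactone
Product: 16 (1R,2S,3S)-1-[3-methoxy-4-(TBSO)phenyl]-3-{[3-methoxy-4-(TBSO)phenyl]methyl}-2-[(TBSO)methyl]butane-1,4-diol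
Conditions: LiBH4, THF, 0 °C to rt
Reagents that add atoms: none
Why: Hydride reduction of a lactone to the diol; the cold, weakly basic medium should reduce faster than it epimerises the cis C4 centre, and the silyl ethers are inert to it.

Step 12
Reactants: 16 diol
Product: 18 (2R,3S,4S)-2-[3-methoxy-4-(TBSO)phenyl]-4-{[3-methoxy-4-(TBSO)phenyl]methyl}-3-[(TBSO)methyl]oxolane, via primary tosylate 17 (not isolated)
Conditions: TsCl (1.1 equiv), pyridine, DMAP (cat.), CH2Cl2, 0 to 40 °C
Reagents that add atoms: none
Why: The primary hydroxyl is sulfonylated much faster than the hindered benzylic one. The C2 hydroxyl then displaces the tosylate at C5 (intramolecular Williamson etherification, 5-exo-tet), which re-forms the O1–C5 bond without touching a stereocentre.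

Step 13
Reactants: 18 tris-silyl oxolane
Product: 19 {(2R,3S,4S)-2-[3-methoxy-4-(TBSO)phenyl]-4-{[3-methoxy-4-(TBSO)phenyl]methyl}oxolan-3-yl}methanol
Conditions: CSA (0.1 equiv), MeOH/CH2Cl2, 0 °C
Reagents that add atoms: none
Why: Acid-catalysed methanolysis removes a primary alkyl silyl ether well before aryl silyl ethers, whose oxygen is less basic. Low temperature and a catalytic amount of acid are chosen to leave the benzylic C2–O1 bond intact.

Step 14
Reactants: 20 caffeic acid
Product: 22 (E)-3-[3,4-bis(TBSO)phenyl]prop-2-enoic acid, via tris-silyl caffeate 21 (not isolated)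
Conditions: TBSCl (3.5 equiv), imidazole, DMF, rt; then AcOH/THF/H2O, rt
Reagents that add atoms: tert-butyldimethylsilyl chloride, CC(C)(C)[Si](C)(C)Cl
Why: Exhaustive silylation followed by mild hydrolysis of the labile silyl ester, which aryl silyl ethers withstand; the alkene geometry is not affected.

Step 15
Reactants: 19 bis-silyl lariciresinol; 22 bis-silyl caffeic acid
Product: 23 {(2R,3S,4S)-2-[3-methoxy-4-(TBSO)phenyl]-4-{[3-methoxy-4-(TBSO)phenyl]methyl}oxolan-3-yl}methyl (E)-3-[3,4-bis(TBSO)phenyl]prop-2-enoate
Conditions: EDC·HCl, DMAP, CH2Cl2, 0 °C to rt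
Reagents that add atoms: none
Why: Steglich esterification of the only free hydroxyl under neutral conditions; nothing epimerisable or acid-labile is exposed.

Step 16
Reactants: 23 tetrasilyl ester
Product: 24 [(2R,3S,4S)-2-(4-hydroxy-3-methoxyphenyl)-4-[(4-hydroxy-3-methoxyphenyl)methyl]oxolan-3-yl]methyl (E)-3-(3,4-dihydroxyphenyl)prop-2-enoate (CNP0132883.1)
Conditions: Bu4NF (5 equiv), AcOH (5 equiv), THF, 0 °C
Reagents that add atoms: none
Why: Fluoride cleaves the four aryl silyl ethers rapidly. The acetic acid buffer keeps the phenols protonated, which protects the cinnamate ester from acyl transfer and the catechol from oxidation.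

## Compound list

1 | vanillin | COc1cc(C=O)ccc1O | starting material
2 | 4-formyl-2-methoxyphenyl 2,2-dimethylpropanoate | COc1cc(C=O)ccc1OC(=O)C(C)(C)C | intermediate
3 | ethyl (E)-4-oxobut-2-enoate | CCOC(=O)/C=C/C=O | starting material
4 | ethyl (2R,3S)-2-[3-methoxy-4-(pivaloyloxy)phenyl]-5-oxooxolane-3-carboxylate | C1C(=O)O[C@@H](c2ccc(OC(=O)C(C)(C)C)c(OC)c2)[C@H]1C(=O)OCC | intermediate
5 | ethyl (2R,3R)-2-[3-methoxy-4-(pivaloyloxy)phenyl]-5-oxooxolane-3-carboxylate | C1C(=O)O[C@@H](c2ccc(OC(=O)C(C)(C)C)c(OC)c2)[C@@H]1C(=O)OCC | intermediate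
6 | trilithium (2R)-2-[(R)-hydroxy(3-methoxy-4-oxidophenyl)methyl]butanedioate (not isolated) | [Li+].[Li+].[Li+].O[C@@H](c1ccc([O-])c(OC)c1)[C@@H](CC(=O)[O-])C(=O)[O-] | intermediate
7 | (2R,3R)-2-(4-hydroxy-3-methoxyphenyl)-5-oxooxolane-3-carboxylic acid | C1C(=O)O[C@@H](c2ccc(O)c(OC)c2)[C@@H]1C(=O)O | intermediate
8 | (4S,5R)-5-(4-hydroxy-3-methoxyphenyl)-4-(hydroxymethyl)oxolan-2-one | C1C(=O)O[C@@H](c2ccc(O)c(OC)c2)[C@@H]1CO | intermediate
9 | (4S,5R)-5-[3-methoxy-4-(TBSO)phenyl]-4-[(TBSO)methyl]oxolan-2-one | C1C(=O)O[C@@H](c2ccc(O[Si](C)(C)C(C)(C)C)c(OC)c2)[C@@H]1CO[Si](C)(C)C(C)(C)C | intermediate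
10 | 3-methoxy-4-(TBSO)benzaldehyde | COc1cc(C=O)ccc1O[Si](C)(C)C(C)(C)C | intermediate
11 | lithium (2R,3S)-2-[3-methoxy-4-(TBSO)phenyl]-3-[(TBSO)methyl]-2,3-dihydrofuran-5-olate, the lithium enolate of 9 (not isolated) | [Li+].[O-]C1=C[C@@H](CO[Si](C)(C)C(C)(C)C)[C@H](c2ccc(O[Si](C)(C)C(C)(C)C)c(OC)c2)O1 | intermediate
12 | (3S,4S,5R)-3-{hydroxy[3-methoxy-4-(TBSO)phenyl]methyl}-5-[3-methoxy-4-(TBSO)phenyl]-4-[(TBSO)methyl]oxolan-2-one, both carbinol epimers | COc1cc(C(O)[C@H]2C(=O)O[C@@H](c3ccc(O[Si](C)(C)C(C)(C)C)c(OC)c3)[C@@H]2CO[Si](C)(C)C(C)(C)C)ccc1O[Si](C)(C)C(C)(C)C | intermediate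
13 | methanesulfonate of 12 at the benzylic hydroxyl (not isolated) | COc1cc(C(OS(C)(=O)=O)[C@H]2C(=O)O[C@@H](c3ccc(O[Si](C)(C)C(C)(C)C)c(OC)c3)[C@@H]2CO[Si](C)(C)C(C)(C)C)ccc1O[Si](C)(C)C(C)(C)C | intermediate
14 | (3E,4S,5R)-3-{[3-methoxy-4-(TBSO)phenyl]methylidene}-5-[3-methoxy-4-(TBSO)phenyl]-4-[(TBSO)methyl]oxolan-2-one | O=C1O[C@@H](c2ccc(O[Si](C)(C)C(C)(C)C)c(OC)c2)[C@H](CO[Si](C)(C)C(C)(C)C)/C1=C\c3ccc(O[Si](C)(C)C(C)(C)C)c(OC)c3 | intermediate
15 | (3S,4S,5R)-3-{[3-methoxy-4-(TBSO)phenyl]methyl}-5-[3-methoxy-4-(TBSO)phenyl]-4-[(TBSO)methyl]oxolan-2-one | COc1cc(C[C@@H]2C(=O)O[C@@H](c3ccc(O[Si](C)(C)C(C)(C)C)c(OC)c3)[C@@H]2CO[Si](C)(C)C(C)(C)C)ccc1O[Si](C)(C)C(C)(C)C | intermediate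
16 | (1R,2S,3S)-1-[3-methoxy-4-(TBSO)phenyl]-3-{[3-methoxy-4-(TBSO)phenyl]methyl}-2-[(TBSO)methyl]butane-1,4-diol | COc1cc(C[C@H](CO)[C@@H](CO[Si](C)(C)C(C)(C)C)[C@@H](O)c2ccc(O[Si](C)(C)C(C)(C)C)c(OC)c2)ccc1O[Si](C)(C)C(C)(C)C | intermediate
17 | (2S,3S,4R)-4-hydroxy-4-[3-methoxy-4-(TBSO)phenyl]-2-{[3-methoxy-4-(TBSO)phenyl]methyl}-3-[(TBSO)methyl]butyl 4-methylbenzenesulfonate (not isolated) | COc1cc(C[C@H](COS(=O)(=O)c2ccc(C)cc2)[C@@H](CO[Si](C)(C)C(C)(C)C)[C@@H](O)c2ccc(O[Si](C)(C)C(C)(C)C)c(OC)c2)ccc1O[Si](C)(C)C(C)(C)C | intermediate
18 | (2R,3S,4S)-2-[3-methoxy-4-(TBSO)phenyl]-4-{[3-methoxy-4-(TBSO)phenyl]methyl}-3-[(TBSO)methyl]oxolane | COc1cc(C[C@@H]2CO[C@@H](c3ccc(O[Si](C)(C)C(C)(C)C)c(OC)c3)[C@@H]2CO[Si](C)(C)C(C)(C)C)ccc1O[Si](C)(C)C(C)(C)C | intermediate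
19 | {(2R,3S,4S)-2-[3-methoxy-4-(TBSO)phenyl]-4-{[3-methoxy-4-(TBSO)phenyl]methyl}oxolan-3-yl}methanol | COc1cc(C[C@@H]2CO[C@@H](c3ccc(O[Si](C)(C)C(C)(C)C)c(OC)c3)[C@@H]2CO)ccc1O[Si](C)(C)C(C)(C)C | intermediate
20 | caffeic acid, (E)-3-(3,4-dihydroxyphenyl)prop-2-enoic acid | O=C(O)/C=C/c1ccc(O)c(O)c1 | starting material
21 | tert-butyldimethylsilyl (E)-3-[3,4-bis(TBSO)phenyl]prop-2-enoate (not isolated) | CC(C)(C)[Si](C)(C)OC(=O)/C=C/c1ccc(O[Si](C)(C)C(C)(C)C)c(O[Si](C)(C)C(C)(C)C)c1 | intermediate
22 | (E)-3-[3,4-bis(TBSO)phenyl]prop-2-enoic acid | O=C(O)/C=C/c1ccc(O[Si](C)(C)C(C)(C)C)c(O[Si](C)(C)C(C)(C)C)c1 | intermediate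
23 | {(2R,3S,4S)-2-[3-methoxy-4-(TBSO)phenyl]-4-{[3-methoxy-4-(TBSO)phenyl]methyl}oxolan-3-yl}methyl (E)-3-[3,4-bis(TBSO)phenyl]prop-2-enoate | COc1cc(C[C@@H]2CO[C@@H](c3ccc(O[Si](C)(C)C(C)(C)C)c(OC)c3)[C@@H]2COC(=O)/C=C/c2ccc(O[Si](C)(C)C(C)(C)C)c(O[Si](C)(C)C(C)(C)C)c2)ccc1O[Si](C)(C)C(C)(C)C | intermediate
24 | [(2R,3S,4S)-2-(4-hydroxy-3-methoxyphenyl)-4-[(4-hydroxy-3-methoxyphenyl)methyl]oxolan-3-yl]methyl (E)-3-(3,4-dihydroxyphenyl)prop-2-enoate (CNP0132883.1) | COc1cc(C[C@@H]2CO[C@@H](c3ccc(O)c(OC)c3)[C@@H]2COC(=O)/C=C/c2ccc(O)c(O)c2)ccc1O | target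

## Count and risks

Total step count: 16. Longest linear sequence: 14 steps (1 to 24 through steps 1–6, 8–13, 15 and 16); steps 7 and 14 are side branches.

**Step 2 (key step).** The enal may annulate with itself faster than with 2, the homoenolate may be protonated at C3 and drained into redox esterification, and face discrimination at the aldehyde may be modest, which would lower enantiomeric purity at C2. Fallback, setting out from 2 and coming back at 7: (R)-4-benzyloxazolidin-2-one is acylated with methyl 4-chloro-4-oxobutanoate to (R)-4-benzyl-3-(4-methoxy-4-oxobutanoyl)oxazolidin-2-one F1. Its boron enolate (Bu2BOTf, iPr2NEt, CH2Cl2, −78 °C) adds to 2 in an Evans syn-aldol reaction to give adduct F2, which lactonises with loss of methanol to the 2,3-trans lactone imide F3 (a syn aldol maps onto a trans lactone). LiOH/H2O2 then removes the auxiliary and the pivalate, and acidification returns acid 7. Steps 2 to 4 are bypassed.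

**Step 10.** Hydrogen may be delivered with poor facial selectivity, because the C2 aryl group lies on the face that must be attacked, or the benzylic lactone C–O bond may undergo hydrogenolysis. Fallback, setting out from 9 and coming back at 15: aldehyde 10 is reduced (NaBH4, MeOH) to [3-methoxy-4-(TBSO)phenyl]methanol F4 and converted by Appel bromination (CBr4, PPh3) to the benzyl bromide F5. Enolate 11, generated from 9 as in step 8, is alkylated with F5 anti to the C3 substituent to give the 3,4-trans lactone F6. Deprotonation with KN(SiMe3)2 gives the potassium enolate F7, and kinetic protonation at −78 °C with 2,6-di-tert-butyl-4-methylphenol from the face anti to C9 gives 15; unconverted F6 can be resubmitted.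

**Step 12.** Sulfonylation may occur at the benzylic hydroxyl, with ionisation and erosion at C2, or the C9 silyl group may migrate to the C2 oxygen and divert the ring closure. Fallback, setting out from 15 and coming back at 18: reduction with iBu2AlH (CH2Cl2, −78 °C) gives the lactol F8 (anomer mixture), and Et3SiH with BF3·OEt2 at −78 °C removes the anomeric hydroxyl through the oxocarbenium ion, so the ring is never opened.

**Step 13.** The acid may ionise the benzylic C2–O1 bond (epimerisation, methanolysis or Friedel–Crafts closure), or the aryl silyl ethers may be lost in part. Fallback, setting out from 18 and coming back at 24: all three silyl groups are removed with Bu4NF/AcOH to give (−)-lariciresinol F9. F9 is esterified with unprotected caffeic acid 20 under Mitsunobu conditions (PPh3, diisopropyl azodicarboxylate, THF, 0 °C), where only the carboxylic acid is acidic enough to act as the pronucleophile and only the aliphatic hydroxyl is activated. Steps 13 to 16 are replaced.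

## Further compounds

F1 | step 2 | (R)-4-benzyl-3-(4-methoxy-4-oxobutanoyl)oxazolidin-2-one | COC(=O)CCC(=O)N1[C@H](Cc2ccccc2)COC1=O
F2 | step 2 | methyl (3R)-3-{[(4R)-4-benzyl-2-oxooxazolidin-3-yl]carbonyl}-4-hydroxy-4-[3-methoxy-4-(pivaloyloxy)phenyl]butanoate, (4R) syn-aldol adduct | COC(=O)C[C@H]([C@@H](O)c1ccc(OC(=O)C(C)(C)C)c(OC)c1)C(=O)N1[C@H](Cc2ccccc2)COC1=O
F3 | step 2 | (4R)-4-benzyl-3-{(2R,3R)-2-[3-methoxy-4-(pivaloyloxy)phenyl]-5-oxooxolane-3-carbonyl}oxazolidin-2-one | C1C(=O)O[C@@H](c2ccc(OC(=O)C(C)(C)C)c(OC)c2)[C@@H]1C(=O)N3[C@H](Cc4ccccc4)COC3=O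
F4 | step 10 | [3-methoxy-4-(TBSO)phenyl]methanol | COc1cc(CO)ccc1O[Si](C)(C)C(C)(C)C
F5 | step 10 | 4-(bromomethyl)-2-methoxy-1-(TBSO)benzene | COc1cc(CBr)ccc1O[Si](C)(C)C(C)(C)C
F6 | step 10 | (3R,4S,5R)-3-{[3-methoxy-4-(TBSO)phenyl]methyl}-5-[3-methoxy-4-(TBSO)phenyl]-4-[(TBSO)methyl]oxolan-2-one (3,4-trans) | COc1cc(C[C@H]2C(=O)O[C@@H](c3ccc(O[Si](C)(C)C(C)(C)C)c(OC)c3)[C@@H]2CO[Si](C)(C)C(C)(C)C)ccc1O[Si](C)(C)C(C)(C)C
F7 | step 10 | potassium enolate of F6 | [K+].[O-]C1=C(Cc2ccc(O[Si](C)(C)C(C)(C)C)c(OC)c2)[C@@H](CO[Si](C)(C)C(C)(C)C)[C@H](c2ccc(O[Si](C)(C)C(C)(C)C)c(OC)c2)O1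
F8 | step 12 | (3S,4S,5R)-3-{[3-methoxy-4-(TBSO)phenyl]methyl}-5-[3-methoxy-4-(TBSO)phenyl]-4-[(TBSO)methyl]oxolan-2-ol (anomer mixture) | COc1cc(C[C@@H]2C(O)O[C@@H](c3ccc(O[Si](C)(C)C(C)(C)C)c(OC)c3)[C@@H]2CO[Si](C)(C)C(C)(C)C)ccc1O[Si](C)(C)C(C)(C)C
F9 | step 13 | (−)-lariciresinol | COc1cc(C[C@@H]2CO[C@@H](c3ccc(O)c(OC)c3)[C@@H]2CO)ccc1O
A1 | alternative 1 | α-diazo lactone with the C9 oxygen as 3-methoxy-4-(triisopropylsilyloxy)benzyl ether and the C2 aryl ring as tosylate | COc1cc(COC[C@@H]2C(=[N+]=[N-])C(=O)O[C@H]2c2ccc(OS(=O)(=O)c3ccc(C)cc3)c(OC)c2)ccc1O[Si](C(C)C)(C(C)C)C(C)C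
A2 | alternative 1 | cis-fused bicyclic lactone ether from C–H insertion | COc1cc([C@H]2OC[C@@H]3[C@H]2C(=O)O[C@H]3c2ccc(OS(=O)(=O)c4ccc(C)cc4)c(OC)c2)ccc1O[Si](C(C)C)(C(C)C)C(C)C
A3 | alternative 2 | cinnamyl ether of the C2 carbinol bearing a terminal epoxide across C3/C9 (epoxide epimers) | COc1cc(/C=C/CO[C@@H](c2ccc(O[Si](C(C)C)(C(C)C)C(C)C)c(OC)c2)C2CO2)ccc1O[Si](C(C)C)(C(C)C)C(C)C
A4 | alternative 2 | bis-O-triisopropylsilyl (−)-lariciresinol with free C9 hydroxyl | COc1cc(C[C@@H]2CO[C@@H](c3ccc(O[Si](C(C)C)(C(C)C)C(C)C)c(OC)c3)[C@@H]2CO)ccc1O[Si](C(C)C)(C(C)C)C(C)C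
A5 | alternative 3 | 5-[3-methoxy-4-(triisopropylsilyloxy)phenyl]furan-2(5H)-one, single enantiomer | COc1cc([C@@H]2OC(=O)C=C2)ccc1O[Si](C(C)C)(C(C)C)C(C)C
A6 | alternative 3 | chloro[3-methoxy-4-(triisopropylsilyloxy)phenyl]methyl (trimethylsilyl)methyl ether | COc1cc(C(Cl)OC[Si](C)(C)C)ccc1O[Si](C(C)C)(C(C)C)C(C)C
A7 | alternative 3 | cis-fused diaryl furofuranone | COc1cc([C@@H]2OC(=O)[C@@H]3[C@H]2CO[C@H]3c2ccc(O[Si](C(C)C)(C(C)C)C(C)C)c(OC)c2)ccc1O[Si](C(C)C)(C(C)C)C(C)C
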